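Two questions stood before me: how much target each of the three new flasks holds at the end, and what shape the row takes. Enzyme turns starting material into target, with second substrate and added ligand also in the flask.

the same everywhere: enzyme 20 µM; added ligand 53 µM

|  | starting material | second substrate | remark | time |
|---|---|---|---|---|
| eta | 0.021 M | 0.10 M | run made earlier |  |
| zeta | 0.063 M | 0.10 M | run made earlier |  |
| Monday's | 0.025 M | 0.100 M |  | 5.0 min |
| Tuesday's | 0.050 M | 0.100 M |  | 5.0 min |
| Thursday's | 0.10 M | 0.100 M |  | 5.0 min |

- eta (time / min: target / %): 0.417: 3.7; 0.833: 8.4; 1.33: 12.3; 2.50: 23.3; 5.00: 45.1
- zeta (time / min: target / %): 1.00: 10.1; 2.00: 18.2; 3.00: 25.2; 4.00: 32.5; 5.00: 42.1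

(scatter of a reading: 0.5 percentage points)

- amount of target at the end, in percent of the starting material charged for Monday's, Tuesday's, Thursday's, in this order
- the shape of the row from first to last (hardly changes / falls, then rises / falls all the way / rises, then falls / rises all the way)

- "hardly changes" means that all values lie within two and a half points (for a concentration: within two and a half percent of the largest)

I worked with the fraction left and folded each run into ln of one over the fraction of starting material left at 5.00 min. For the eta run that gave 0.600, and I called this number the depth. It says how many e-fold reductions the charge has undergone by that time. The zeta run, with its larger charge, gave 0.546. If each molecule's chance of reacting were independent of the charge, depth would be the same in every flask, and the mean depth would put the whole row at 43.6%.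

One number was not quite enough. The two depths differ by 0.0532, while the scatter of that difference, reckoned from the scatter of the two readings, is 0.0126, so the gap is larger than the scatter. I therefore let one over the depth rise in a straight line with the charge. That assumption is mine, and it gave depths of 0.594, 0.562 and 0.507. These mean 44.8%, 43.0% and 39.8% of target, a row that falls throughout.

The forecast, extrapolating a “small real decline with charge”, said 45%, 43% and 39.5%, and that the row falls all the way. Its figures differ from mine at the ends of the row, but its shape is the same as mine.

The flasks gave 44.9%, 42.9% and 39.4%, and the row falls all the way.

    starting material + enzyme ⇌ complex A (K = 5.80 /M, k = 19000 /M/s)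
    complex A → enzyme + target (k = 43.0 /s)
    second substrate + enzyme ⇌ complex B (K = 16.0 /M, k = 51000 /M/s)
    complex B → enzyme + second product (k = 47.0 /s)
    enzyme + added ligand ⇌ idle complex (K = 6500 /M, k = 390 /M/s)
    second substrate + complex B → spent catalyst (k = 0.0360 /M/s)

What to watch is the fraction left. Monday's flask ended at a depth of 0.596 and Thursday's flask at 0.501, which is 0.835 of the depth read from the eta run, so Thursday's depth was smaller than Monday's. The reverse step, complex A to starting material + enzyme, is one part of what made the row fall. In a run without that reverse step, the change of target from Monday's flask to Thursday's flask went from −5.4 percentage points to 0 points.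

(The runs were generated by integration with constants of no real substance; noise was put on by code.)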